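**Strategy.** The target is cut at the C8–O aryl ether bond (C7 = carbonyl carbon, C8 = OCH(CH3) carbon), so the skeleton comes from an α-bromopropiophenone and methoxyeugenol with no stereocontrol. Stereochemistry is installed afterwards. The racemic α-aryloxy ketone is reduced by a chiral Ru hydride while C8 epimerises, so one operation converts both enantiomers into a single threo (1R,2R) carbinol. A non-epimerising oxidation then removes the temporary C7 centre. The key step exploits the acidic C8–H, flanked by the C7 aryl ketone on the 3,4,5-trimethoxyphenyl ring and the ether oxygen of the 4-allyl-2,6-dimethoxyphenyl ring, together with the reducible C7=O beside it.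

Key step: step 5

Assumption: the (S,S)-catalyst is expected to give the (1R) carbinol by analogy with benzoin-type substrates; because C7 is erased in step 6, only the C8 configuration of the alcohol matters, and the (R,R)-catalyst would be substituted if the first batch showed the opposite C8 outcome.

**Step 1**
Reactants: 1 3,4,5-trimethoxybenzaldehyde; 2 ethylmagnesium bromide
Product: 4 rac-1-(3,4,5-trimethoxyphenyl)propan-1-ol, via bromomagnesium alkoxide 3 (not isolated)
Conditions: EtMgBr (1.2 equiv), THF, 0 °C to rt; sat. aq NH4Cl
Reagents that add atoms: ethylmagnesium bromide (compound 2), CC[Mg]Br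
Why: Grignard addition of the ethyl nucleophile to the non-enolisable aromatic aldehyde should form the C7–C8 bond cleanly; the carbinol centre is racemic and is destroyed in step 2, so no control is needed.

**Step 2**
Reactants: 4 rac-1-(3,4,5-trimethoxyphenyl)propan-1-ol
Product: 5 1-(3,4,5-trimethoxyphenyl)propan-1-one
Conditions: activated MnO2 (10 equiv), CH2Cl2, rt
Reagents that add atoms: none
Why: Benzylic alcohol oxidation with activated MnO2 is selective for the electron-rich benzylic carbinol and leaves the methyl ethers untouched.

**Step 3**
Reactants: 5 1-(3,4,5-trimethoxyphenyl)propan-1-one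
Product: 6 rac-2-bromo-1-(3,4,5-trimethoxyphenyl)propan-1-one
Conditions: CuBr2 (2.1 equiv), EtOAc/CHCl3 (1:1), reflux
Reagents that add atoms: copper dibromide, [Cu+2].[Br-].[Br-]
Why: α-Halogenation of a ketone through its enol with CuBr2 should brominate the only enolisable carbon and spare the acyl-deactivated trimethoxyarene; the new C8 centre is racemic by design.

**Step 4**
Reactants: 6 rac-2-bromo-1-(3,4,5-trimethoxyphenyl)propan-1-one; 7 4-allyl-2,6-dimethoxyphenol (methoxyeugenol)
Product: 9 rac-2-(4-allyl-2,6-dimethoxyphenoxy)-1-(3,4,5-trimethoxyphenyl)propan-1-one, via potassium phenolate 8 (not isolated)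
Conditions: K2CO3 (2 equiv), acetone, 50 °C, N2
Reagents that add atoms: none
Why: Williamson ether synthesis, in which the phenolate displaces a bromide activated toward SN2 by the adjacent carbonyl; the weak carbonate base at 50 °C should leave the allyl group unconjugated, and the racemic C8 centre is what step 5 requires.

**Step 5**
Reactants: 9 rac-2-(4-allyl-2,6-dimethoxyphenoxy)-1-(3,4,5-trimethoxyphenyl)propan-1-one
Product: 11 (1R,2R)-2-(4-allyl-2,6-dimethoxyphenoxy)-1-(3,4,5-trimethoxyphenyl)propan-1-ol (threo), via achiral enol 10 (not isolated)
Conditions: RuCl(p-cymene)[(S,S)-TsDPEN] (2 mol %), HCO2H (3 equiv), DBU (4 equiv), DMF, 35 °C, Ar; chromatography, then recrystallisation of the threo isomer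
Reagents that add atoms: none
Why: Asymmetric transfer hydrogenation of the Noyori type, run as a dynamic kinetic resolution: formate turns the precatalyst into an 18-electron Ru–H/N–H complex that passes hydride to C7 and a proton to the carbonyl oxygen through an outer-sphere six-membered transition state, while DBU keeps the two ketone enantiomers in equilibrium through enol 10. The closest known reaction type is the stereoconvergent transfer hydrogenation of racemic benzoin and of α-alkoxy or α-aryloxy ketones to single threo β-oxygenated alcohols. No ring is closed; the only bond made is C7–H. C7 (R) is set by the (S,S)-TsDPEN ligand, which fixes the carbonyl face through the CH/π contact between the p-cymene ligand and the 3,4,5-trimethoxyphenyl ring, and C8 (R) is set by substrate matching, because only in the (R)-ketone can the bulky 2,6-dimethoxyaryloxy group stand anti to the incoming hydride (polar Felkin–Anh arrangement) on that face. The step needs C8 epimerisation faster than reduction of the mismatched enantiomer, which the C8–H flanked by the aryl ketone and the ether oxygen should provide once an amidine base is present (triethylamine alone is judged too weak), and it needs C=O over C=C selectivity, which follows from a coordinatively saturated hydride that cannot bind the allyl alkene. Erythro material is removed here, so that the enantiomeric purity of the threo alcohol becomes the C8 purity of the target.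

**Step 6**
Reactants: 11 (1R,2R)-2-(4-allyl-2,6-dimethoxyphenoxy)-1-(3,4,5-trimethoxyphenyl)propan-1-ol
Product: 12 (R)-2-(4-allyl-2,6-dimethoxyphenoxy)-1-(3,4,5-trimethoxyphenyl)propan-1-one
Conditions: Dess–Martin periodinane (1.3 equiv), NaHCO3 (5 equiv), CH2Cl2, 0 °C to rt; cold aq Na2S2O3/pH 7 phosphate buffer; short silica plug
Reagents that add atoms: none
Why: Dess–Martin oxidation converts the benzylic carbinol into the ketone under buffered, amine-free conditions, so the C8–H, which needs an amidine-strength base to exchange, should stay untouched; C8 (R) is carried into the target while the C7 centre is erased, and the enantiomeric purity is checked by chiral HPLC.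

**Compound list**
1 | 3,4,5-trimethoxybenzaldehyde | COc1cc(C=O)cc(OC)c1OC | starting material
2 | ethylmagnesium bromide | CC[Mg]Br | starting material
3 | bromomagnesium rac-1-(3,4,5-trimethoxyphenyl)propan-1-olate | CCC(O[Mg]Br)c1cc(OC)c(OC)c(OC)c1 | intermediate (not isolated)
4 | rac-1-(3,4,5-trimethoxyphenyl)propan-1-ol | CCC(O)c1cc(OC)c(OC)c(OC)c1 | intermediate
5 | 1-(3,4,5-trimethoxyphenyl)propan-1-one | CCC(=O)c1cc(OC)c(OC)c(OC)c1 | intermediate
6 | rac-2-bromo-1-(3,4,5-trimethoxyphenyl)propan-1-one | CC(Br)C(=O)c1cc(OC)c(OC)c(OC)c1 | intermediate
7 | 4-allyl-2,6-dimethoxyphenol (methoxyeugenol) | C=CCc1cc(OC)c(O)c(OC)c1 | starting material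
8 | potassium 4-allyl-2,6-dimethoxyphenolate | C=CCc1cc(OC)c([O-])c(OC)c1.[K+] | intermediate (not isolated)
9 | rac-2-(4-allyl-2,6-dimethoxyphenoxy)-1-(3,4,5-trimethoxyphenyl)propan-1-one | C=CCc1cc(OC)c(OC(C)C(=O)c2cc(OC)c(OC)c(OC)c2)c(OC)c1 | intermediate
10 | 2-(4-allyl-2,6-dimethoxyphenoxy)-1-(3,4,5-trimethoxyphenyl)prop-1-en-1-ol (achiral enol of 9) | C=CCc1cc(OC)c(OC(C)=C(O)c2cc(OC)c(OC)c(OC)c2)c(OC)c1 | intermediate (not isolated)
11 | (1R,2R)-2-(4-allyl-2,6-dimethoxyphenoxy)-1-(3,4,5-trimethoxyphenyl)propan-1-ol (threo) | C=CCc1cc(OC)c(O[C@H](C)[C@H](O)c2cc(OC)c(OC)c(OC)c2)c(OC)c1 | intermediate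
12 | (R)-2-(4-allyl-2,6-dimethoxyphenoxy)-1-(3,4,5-trimethoxyphenyl)propan-1-one (CNP0127876.1) | C=CCc1cc(OC)c(O[C@H](C)C(=O)c2cc(OC)c(OC)c(OC)c2)c(OC)c1 | target

**Totals**
Total step count: 6. Longest linear sequence: 6 steps (from 1 to 12).

**Steps most likely to fail**

1. Step 5. The risk is that epimerisation at C8 does not keep pace with hydride transfer, or that the threo preference is weak, so the reaction behaves as a plain kinetic resolution and gives diastereomer mixtures. The fallback gives up the dynamic regime and resolves instead. Setting out from 9, the same hydride catalyst is used in acidic HCO2H/Et3N (5:2) without DBU and stopped near half conversion. Only the matched (R)-ketone should then be reduced to 11, which is separated by chromatography from the unreacted ketone, (S)-2-(4-allyl-2,6-dimethoxyphenoxy)-1-(3,4,5-trimethoxyphenyl)propan-1-one F1. F1 is racemised in a separate flask (DBU, toluene, 60 °C) back to 9 and recycled. The route is rejoined at 11.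

2. Step 6. The risk is partial loss of the C8 configuration through enolisation of the product during oxidation, work-up or chromatography. The fallback is a chiral-pool route with no oxidation next to C8, which also makes step 5 unnecessary. Setting out from 7, Mitsunobu etherification with commercial ethyl (S)-lactate (PPh3, DIAD, THF, 0 °C to rt, inversion at carbon) should give ethyl (R)-2-(4-allyl-2,6-dimethoxyphenoxy)propanoate F2. Aminolysis with MeNH(OMe)·HCl and isopropylmagnesium chloride (THF, −20 °C) should give (R)-2-(4-allyl-2,6-dimethoxyphenoxy)-N-methoxy-N-methylpropanamide F3. Addition of commercial 3,4,5-trimethoxyphenylmagnesium bromide (THF, 0 °C) forms a chelated tetrahedral adduct that releases the ketone only on cold aqueous NH4Cl quench. The route is rejoined at 12.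

3. Step 3. The risk is competing electrophilic bromination of the electron-rich ring or a second bromination at C8. The fallback fixes the nucleophilic site before the halogen is introduced. Setting out from 5, soft enolisation (TMSOTf, Et3N, CH2Cl2, 0 °C) should give (Z)-trimethyl{[1-(3,4,5-trimethoxyphenyl)prop-1-en-1-yl]oxy}silane F4. One equivalent of NBS in THF at −78 to 0 °C then brominates the enol ether carbon far faster than the arene. The route is rejoined at 6.

**Further compounds**
F1 | step 5 | (S)-2-(4-allyl-2,6-dimethoxyphenoxy)-1-(3,4,5-trimethoxyphenyl)propan-1-one | C=CCc1cc(OC)c(O[C@@H](C)C(=O)c2cc(OC)c(OC)c(OC)c2)c(OC)c1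
F2 | step 6 | ethyl (R)-2-(4-allyl-2,6-dimethoxyphenoxy)propanoate | C=CCc1cc(OC)c(O[C@H](C)C(=O)OCC)c(OC)c1
F3 | step 6 | (R)-2-(4-allyl-2,6-dimethoxyphenoxy)-N-methoxy-N-methylpropanamide | C=CCc1cc(OC)c(O[C@H](C)C(=O)N(C)OC)c(OC)c1
F4 | step 3 | (Z)-trimethyl{[1-(3,4,5-trimethoxyphenyl)prop-1-en-1-yl]oxy}silane | C/C=C(\O[Si](C)(C)C)c1cc(OC)c(OC)c(OC)c1
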